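**Retrosynthetic overview**
1. Target ⇒ hydrogenolysis of four benzyl ethers and 3-O-methylation ⇒ 5,7,3',5'-tetra-O-benzyl flavonol ⇒ C3 oxygenation of the corresponding flavone.
2. Flavone ⇒ O1–C2 disconnection (oxidative oxa-Michael cyclisation) ⇒ 2'-hydroxychalcone.
3. Key C–C disconnection at Cα=Cβ of the chalcone ⇒ intermolecular Claisen–Schmidt aldol condensation of a ring A methyl ketone with a ring B aldehyde.
4. Ring A ketone ⇐ phloracetophenone (bis-benzylation, dibromination, double methoxylation). Its substitution is mirror-symmetric, so either ortho OH may close ring C. Ring B aldehyde ⇐ methyl gallate (4-O-methylation, benzylation, ester to CHO).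
5. Ring order: rings A and B are bought as arenes. Ring C is the only ring made, after the aldol step.

Assumption: the target SMILES holds no stereocentre and no stereogenic axis, so the compound is achiral and there is no enantiomer to select; the only stereodescriptor on the route is the E alkene of 11, and the sp3 centres of 10, 12 and 14 are racemic and are erased again.

**Route**

Step 1
Reactants: 1 2',4',6'-trihydroxyacetophenone (phloracetophenone)
Product: 2 4',6'-bis(benzyloxy)-2'-hydroxyacetophenone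
Conditions: BnBr (2.1 equiv), K2CO3 (2.5 equiv), DMF, 60 °C, 4 h
Reagents that add atoms: benzyl bromide, BrCc1ccccc1
Why: Williamson ether synthesis in which the OH hydrogen-bonded to the acetyl C=O is the least nucleophilic, and because the two ortho OH groups are equivalent the one that stays free leaves a single bis-ether.

Step 2
Reactants: 2 4',6'-bis(benzyloxy)-2'-hydroxyacetophenone
Product: 3 4',6'-bis(benzyloxy)-3',5'-dibromo-2'-hydroxyacetophenone
Conditions: NBS (2.05 equiv), MeCN/CH2Cl2, 0 °C to rt, dark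
Reagents that add atoms: N-bromosuccinimide, O=C1CCC(=O)N1Br
Why: Electrophilic aromatic bromination of the only two ring C–H positions, each activated by three oxygen substituents, is far faster than attack on the benzyl rings or the ketone alpha carbon and leaves no regiochemical choice.

Step 3
Reactants: 3 4',6'-bis(benzyloxy)-3',5'-dibromo-2'-hydroxyacetophenone
Product: 4 4',6'-bis(benzyloxy)-2'-hydroxy-3',5'-dimethoxyacetophenone
Conditions: NaOMe (25% in MeOH, 10 equiv), CuBr (0.5 equiv), DMF, 110 °C, N2, 8 h; then 1 M HCl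
Reagents that add atoms: sodium methoxide, C[O-].[Na+]
Why: CuBr-catalysed Ullmann-type methoxylation accepts bromides flanked by two oxygen substituents because methoxide is small, and the substrate reacts as its sodium phenoxide, which keeps the hindered ketone from condensing.

Step 4
Reactants: 5 methyl gallate (methyl 3,4,5-trihydroxybenzoate)
Product: 6 methyl 3,5-dihydroxy-4-methoxybenzoate
Conditions: MeI (1.05 equiv), K2CO3 (1.0 equiv), DMF, 0 °C to rt, 16 h; chromatography or recrystallisation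
Reagents that add atoms: iodomethane, CI
Why: Chemoselective Williamson O-methylation works because the 4-OH para to the ester is the most acidic phenol, so with one equivalent of base and MeI its phenoxide is alkylated preferentially.

Step 5
Reactants: 6 methyl 3,5-dihydroxy-4-methoxybenzoate
Product: 7 methyl 3,5-bis(benzyloxy)-4-methoxybenzoate
Conditions: BnBr (2.4 equiv), K2CO3 (3 equiv), DMF, 60 °C
Reagents that add atoms: benzyl bromide, BrCc1ccccc1
Why: Exhaustive Williamson ether synthesis on the two remaining equivalent phenols has no selectivity issue.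

Step 6
Reactants: 7 methyl 3,5-bis(benzyloxy)-4-methoxybenzoate
Product: 8 [3,5-bis(benzyloxy)-4-methoxyphenyl]methanol
Conditions: LiAlH4 (1.2 equiv), THF, 0 °C to rt; H2O/aq NaOH quench
Reagents that add atoms: none
Why: Hydride reduction of the ester to the primary alcohol by LiAlH4 leaves aryl benzyl and methyl ethers untouched.

Step 7
Reactants: 8 [3,5-bis(benzyloxy)-4-methoxyphenyl]methanol
Product: 9 3,5-bis(benzyloxy)-4-methoxybenzaldehyde
Conditions: activated MnO2 (10 equiv), CH2Cl2, rt
Reagents that add atoms: none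
Why: Heterogeneous MnO2 oxidation is selective for benzylic alcohols and stops at the aldehyde.

Step 8
Reactants: 4 4',6'-bis(benzyloxy)-2'-hydroxy-3',5'-dimethoxyacetophenone; 9 3,5-bis(benzyloxy)-4-methoxybenzaldehyde
Product: 11 (E)-2'-hydroxy-4',6',3,5-tetrakis(benzyloxy)-3',5',4-trimethoxychalcone, via aldol adduct 10 (not isolated)
Conditions: KOH (50% aq, 15 equiv), EtOH/THF 2:1, rt, 48 h; then 1 M HCl
Reagents that add atoms: none
Why: In this Claisen–Schmidt crossed aldol condensation only 4 can enolise and only 9 is a non-enolisable acceptor, and E1cB dehydration of 10 erases the carbinol stereocentre and gives the conjugated E alkene under thermodynamic control.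

Step 9
Reactants: 11 (E)-2'-hydroxy-4',6',3,5-tetrakis(benzyloxy)-3',5',4-trimethoxychalcone
Product: 13 5,7,3',5'-tetrakis(benzyloxy)-6,8,4'-trimethoxyflavone, via flavanone 12 (not isolated)
Conditions: I2 (0.1 equiv), DMSO, 130 °C, 3 h; aq Na2S2O3 wash
Reagents that add atoms: none
Why: Intramolecular oxa-Michael addition of the 2'-OH closes ring C and iodine-catalysed dehydrogenation with DMSO as terminal oxidant converts the flavanone into the flavone, removing the transient C2 stereocentre.

Step 10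
Reactants: 13 5,7,3',5'-tetrakis(benzyloxy)-6,8,4'-trimethoxyflavone
Product: 15 5,7,3',5'-tetrakis(benzyloxy)-3-hydroxy-6,8,4'-trimethoxyflavone, via flavone epoxide 14 (not isolated)
Conditions: DMDO (ca. 0.07 M in acetone, 2.5 equiv), CH2Cl2, 0 °C to rt; then p-TsOH·H2O (0.1 equiv), CH2Cl2, rt
Reagents that add atoms: dimethyldioxirane, CC1(C)OO1
Why: Epoxidation of the enol-ether-like C2=C3 bond by neutral DMDO followed by acid-catalysed epoxide opening at C2 and loss of H-3 gives the flavonol with no stereocentre left, and it avoids the aurone formation that Algar–Flynn–Oyamada oxidation shows for 6'-alkoxychalcones.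

Step 11
Reactants: 15 5,7,3',5'-tetrakis(benzyloxy)-3-hydroxy-6,8,4'-trimethoxyflavone
Product: 16 5,7,3',5'-tetrakis(benzyloxy)-3,6,8,4'-tetramethoxyflavone
Conditions: MeI (3 equiv), K2CO3 (3 equiv), DMF, rt
Reagents that add atoms: iodomethane, CI
Why: Williamson O-methylation of the only free hydroxyl group in the molecule is unambiguous.

Step 12
Reactants: 16 5,7,3',5'-tetrakis(benzyloxy)-3,6,8,4'-tetramethoxyflavone
Product: 17 5,7,3',5'-tetrahydroxy-3,6,8,4'-tetramethoxyflavone
Conditions: H2 (1 atm), 10% Pd/C, THF/MeOH 1:1, rt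
Reagents that add atoms: none
Why: Catalytic hydrogenolysis cleaves all four aryl benzyl ethers, while the methyl ethers and the tetrasubstituted vinylogous-ester C2=C3 bond are inert at 1 atm, and the product is achiral.

**Compound list**
1 | 2',4',6'-trihydroxyacetophenone | CC(=O)c1c(O)cc(O)cc1O | starting material
2 | 4',6'-bis(benzyloxy)-2'-hydroxyacetophenone | CC(=O)c1c(O)cc(OCc2ccccc2)cc1OCc1ccccc1 | intermediate
3 | 4',6'-bis(benzyloxy)-3',5'-dibromo-2'-hydroxyacetophenone | CC(=O)c1c(O)c(Br)c(OCc2ccccc2)c(Br)c1OCc1ccccc1 | intermediate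
4 | 4',6'-bis(benzyloxy)-2'-hydroxy-3',5'-dimethoxyacetophenone | CC(=O)c1c(O)c(OC)c(OCc2ccccc2)c(OC)c1OCc1ccccc1 | intermediate
5 | methyl gallate | COC(=O)c1cc(O)c(O)c(O)c1 | starting material
6 | methyl 3,5-dihydroxy-4-methoxybenzoate | COC(=O)c1cc(O)c(OC)c(O)c1 | intermediate
7 | methyl 3,5-bis(benzyloxy)-4-methoxybenzoate | COC(=O)c1cc(OCc2ccccc2)c(OC)c(OCc2ccccc2)c1 | intermediate
8 | [3,5-bis(benzyloxy)-4-methoxyphenyl]methanol | OCc1cc(OCc2ccccc2)c(OC)c(OCc2ccccc2)c1 | intermediate
9 | 3,5-bis(benzyloxy)-4-methoxybenzaldehyde | O=Cc1cc(OCc2ccccc2)c(OC)c(OCc2ccccc2)c1 | intermediate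
10 | racemic 1-[4,6-bis(benzyloxy)-2-hydroxy-3,5-dimethoxyphenyl]-3-[3,5-bis(benzyloxy)-4-methoxyphenyl]-3-hydroxypropan-1-one (aldol adduct, not isolated) | O=C(CC(O)c1cc(OCc2ccccc2)c(OC)c(OCc2ccccc2)c1)c1c(O)c(OC)c(OCc2ccccc2)c(OC)c1OCc1ccccc1 | intermediate
11 | (E)-1-[4,6-bis(benzyloxy)-2-hydroxy-3,5-dimethoxyphenyl]-3-[3,5-bis(benzyloxy)-4-methoxyphenyl]prop-2-en-1-one (chalcone) | O=C(/C=C/c1cc(OCc2ccccc2)c(OC)c(OCc2ccccc2)c1)c1c(O)c(OC)c(OCc2ccccc2)c(OC)c1OCc1ccccc1 | intermediate
12 | racemic 5,7-bis(benzyloxy)-2-[3,5-bis(benzyloxy)-4-methoxyphenyl]-6,8-dimethoxychroman-4-one (flavanone, not isolated) | O=C1CC(c2cc(OCc3ccccc3)c(OC)c(OCc3ccccc3)c2)Oc2c(OC)c(OCc3ccccc3)c(OC)c(OCc3ccccc3)c21 | intermediate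
13 | 5,7-bis(benzyloxy)-2-[3,5-bis(benzyloxy)-4-methoxyphenyl]-6,8-dimethoxy-4H-chromen-4-one (flavone) | O=c1cc(-c2cc(OCc3ccccc3)c(OC)c(OCc3ccccc3)c2)oc2c(OC)c(OCc3ccccc3)c(OC)c(OCc3ccccc3)c12 | intermediate
14 | racemic 2,3-epoxide of flavone 13 (oxirane fused cis on C2–C3, not isolated) | O=C1C2OC2(c2cc(OCc3ccccc3)c(OC)c(OCc3ccccc3)c2)Oc2c(OC)c(OCc3ccccc3)c(OC)c(OCc3ccccc3)c21 | intermediate
15 | 5,7-bis(benzyloxy)-2-[3,5-bis(benzyloxy)-4-methoxyphenyl]-3-hydroxy-6,8-dimethoxy-4H-chromen-4-one (flavonol) | O=c1c(O)c(-c2cc(OCc3ccccc3)c(OC)c(OCc3ccccc3)c2)oc2c(OC)c(OCc3ccccc3)c(OC)c(OCc3ccccc3)c12 | intermediate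
16 | 5,7-bis(benzyloxy)-2-[3,5-bis(benzyloxy)-4-methoxyphenyl]-3,6,8-trimethoxy-4H-chromen-4-one | COc1c(-c2cc(OCc3ccccc3)c(OC)c(OCc3ccccc3)c2)oc2c(OC)c(OCc3ccccc3)c(OC)c(OCc3ccccc3)c2c1=O | intermediate
17 | 5,7,3',5'-tetrahydroxy-3,6,8,4'-tetramethoxyflavone | COc1c(O)cc(-c2oc3c(OC)c(O)c(OC)c(O)c3c(=O)c2OC)cc1O | target

**Totals**
Total step count: 12.
Longest linear sequence: 9 steps (steps 4 to 12, from methyl gallate). The ring A branch contributes steps 1 to 3.

**Three steps most likely to fail**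

Step 3, the double methoxylation of bromides flanked by two oxygens in the presence of a methyl ketone. The risks are hydrodebromination, a stalled second exchange and side reactions of the acetyl group. The fallback moves the C–O coupling behind the closure of ring C and sets out from 3.
- KOH-mediated Claisen–Schmidt condensation of 3 with 9 passes through the dibromo aldol adduct F1 and gives the (E)-3',5'-dibromochalcone F2.
- I2 in DMSO at 130 °C closes this through the 6,8-dibromoflavanone F3 to the 6,8-dibromoflavone F4, which has neither an enolisable ketone nor a free phenol.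
- NaOMe/CuBr in DMF/MeOH then replaces both bromides, and any pyrone opened reversibly by methoxide recloses on acidic work-up.
- The fallback comes back to the route at 13.

Step 4, the mono-O-methylation of a triphenol. The risks are over-alkylation and 3-O-methyl isomers. The fallback uses protecting-group control instead of acidity control and sets out from 5.
- Ac2O/pyridine gives methyl 3,4,5-triacetoxybenzoate F5.
- With K2CO3 and MeI in refluxing acetone the 4-acetate, the most labile because it is para to the ester, is cleaved first to methyl 3,5-diacetoxy-4-hydroxybenzoate F6.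
- This is methylated at once as its phenoxide to methyl 3,5-diacetoxy-4-methoxybenzoate F7.
- Catalytic K2CO3 in MeOH then removes the two remaining acetates.
- The fallback comes back to the route at 6.

Step 10, the DMDO oxidation of a very electron-rich substrate carrying benzyl ethers. The risks are incomplete conversion and benzylic or arene over-oxidation. The fallback replaces electrophilic epoxidation by carbanion chemistry and sets out from 13.
- LDA in THF at −78 °C removes H-3 to give the 3-lithioflavone F8.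
- B(OMe)3 traps it as the dimethyl flavon-3-ylboronate F9.
- H2O2/AcOH oxidises the C–B bond to C–OH.
- The fallback comes back to the route at 15.

**Further compounds**
F1 | step 3 | racemic 1-[4,6-bis(benzyloxy)-3,5-dibromo-2-hydroxyphenyl]-3-[3,5-bis(benzyloxy)-4-methoxyphenyl]-3-hydroxypropan-1-one | O=C(CC(O)c1cc(OCc2ccccc2)c(OC)c(OCc2ccccc2)c1)c1c(O)c(Br)c(OCc2ccccc2)c(Br)c1OCc1ccccc1
F2 | step 3 | (E)-1-[4,6-bis(benzyloxy)-3,5-dibromo-2-hydroxyphenyl]-3-[3,5-bis(benzyloxy)-4-methoxyphenyl]prop-2-en-1-one | O=C(/C=C/c1cc(OCc2ccccc2)c(OC)c(OCc2ccccc2)c1)c1c(O)c(Br)c(OCc2ccccc2)c(Br)c1OCc1ccccc1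
F3 | step 3 | racemic 5,7-bis(benzyloxy)-2-[3,5-bis(benzyloxy)-4-methoxyphenyl]-6,8-dibromochroman-4-one | O=C1CC(c2cc(OCc3ccccc3)c(OC)c(OCc3ccccc3)c2)Oc2c(Br)c(OCc3ccccc3)c(Br)c(OCc3ccccc3)c21
F4 | step 3 | 5,7-bis(benzyloxy)-2-[3,5-bis(benzyloxy)-4-methoxyphenyl]-6,8-dibromo-4H-chromen-4-one | O=c1cc(-c2cc(OCc3ccccc3)c(OC)c(OCc3ccccc3)c2)oc2c(Br)c(OCc3ccccc3)c(Br)c(OCc3ccccc3)c12
F5 | step 4 | methyl 3,4,5-triacetoxybenzoate | COC(=O)c1cc(OC(C)=O)c(OC(C)=O)c(OC(C)=O)c1
F6 | step 4 | methyl 3,5-diacetoxy-4-hydroxybenzoate | COC(=O)c1cc(OC(C)=O)c(O)c(OC(C)=O)c1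
F7 | step 4 | methyl 3,5-diacetoxy-4-methoxybenzoate | COC(=O)c1cc(OC(C)=O)c(OC)c(OC(C)=O)c1
F8 | step 10 | 3-lithio-5,7-bis(benzyloxy)-2-[3,5-bis(benzyloxy)-4-methoxyphenyl]-6,8-dimethoxy-4H-chromen-4-one | [Li]c1c(-c2cc(OCc3ccccc3)c(OC)c(OCc3ccccc3)c2)oc2c(OC)c(OCc3ccccc3)c(OC)c(OCc3ccccc3)c2c1=O
F9 | step 10 | dimethyl {5,7-bis(benzyloxy)-2-[3,5-bis(benzyloxy)-4-methoxyphenyl]-6,8-dimethoxy-4-oxo-4H-chromen-3-yl}boronate | COB(OC)c1c(-c2cc(OCc3ccccc3)c(OC)c(OCc3ccccc3)c2)oc2c(OC)c(OCc3ccccc3)c(OC)c(OCc3ccccc3)c2c1=O
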